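A direct plan would join two preformed rings at the bridging CH2: the enolate of acetylfilicinic acid A1, made by double C-methylation of an acylphloroglucinol, would add to the o-quinone methide A3 released from the aminomethylated aryl ketone A2. Its weakest steps would be:
- the dearomatising gem-dimethylation that makes A1, because mono-, tri- and O-methylated products would form beside it;
- the aminomethylation that gives A2, because the arene has two equivalent nucleophilic ring carbons, and placing the butanoyl group between the two hydroxyls would first cost a protection, metalation and deprotection sequence;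
- the union of A3 with A1, because this Michael addition is reversible in base, so the methylene group could migrate to give symmetrical dimers and excess A1 would be needed.

Ring B, a 2-acetylcyclohexane-1,3,5-trione with oxygen on alternate carbons, is a folded C8 tetraketide. The route therefore closes it last from an open chain, as a polyketide synthase closes an acylphloroglucinol: a linear 3,5,7-triketo ester that already carries the gem-dimethyl carbon (C2) and the whole aryl-CH2 branch (C4) undergoes C6→C1 Claisen cyclisation. One operation would form the last ring bond, leave acetyl outside the ring and give the target. The bridging CH2 is a chain carbon from acrylic acid (through a dihydrocoumarin), the quaternary carbon comes from methyl isobutyrate and C5–C8 from diketene; no dearomatising methylation, aminomethylation or union of two preformed rings at a methylene group is needed.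

Key step: step 5

Remark: ring B is written in the enol form of the target SMILES (its β-triketone tautomers are one compound), open-chain polyketones are drawn as keto forms, and the chain atoms of 9 and 12 are numbered from the ester carbon (C1).

Step 1
Reactants: 1 1-(2,4,6-trihydroxyphenyl)butan-1-one; 2 dimethyl sulfate
Product: 3 1-(2,6-dihydroxy-4-methoxyphenyl)butan-1-one
Conditions: Me2SO4 (1.0 equiv), K2CO3 (1.05 equiv), acetone, reflux, 4 h
Reagents that add atoms: dimethyl sulfate, COS(=O)(=O)OC
Why: Williamson ether synthesis; the 4-OH, para to the carbonyl, is the most acidic hydroxyl and the only one not held in a hydrogen bond to the ketone, so one equivalent of base and sulfate should methylate it selectively.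

Step 2
Reactants: 3 1-(2,6-dihydroxy-4-methoxyphenyl)butan-1-one; 4 acrylic acid
Product: 6 8-butanoyl-7-hydroxy-5-methoxy-3,4-dihydro-2H-chromen-2-one, via 3-(3-butanoyl-2,4-dihydroxy-6-methoxyphenyl)propanoic acid 5 (not isolated)
Conditions: acrylic acid (2 equiv), 4-CH3C6H4SO3H·H2O (0.3 equiv), toluene, reflux, Dean–Stark, 12 h
Reagents that add atoms: acrylic acid, C=CC(=O)O
Why: Acid-catalysed Friedel–Crafts conjugate addition (hydroarylation) at one of the two equivalent free ring carbons, then lactonisation with the neighbouring hydroxyl; the aryl ester deactivates the ring against a second alkylation, and the lactone is both a protected phenol and an activated 3-arylpropanoyl donor.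

Step 3
Reactants: 6 8-butanoyl-7-hydroxy-5-methoxy-3,4-dihydro-2H-chromen-2-one; 7 methyl 2-methylpropanoate
Product: 9 methyl 5-(3-butanoyl-2,4-dihydroxy-6-methoxyphenyl)-2,2-dimethyl-3-oxopentanoate, via lithium enolate 8 (not isolated)
Conditions: 7 (3.2 equiv), LiN(iPr)2 (3.1 equiv), THF, −78 °C, 30 min; then 6 (1.0 equiv) in THF, −78 → −20 °C, 2 h; AcOH (excess), −20 °C; work-up at pH 5
Reagents that add atoms: methyl 2-methylpropanoate, COC(=O)C(C)C
Why: Crossed Claisen condensation: after the first equivalent of enolate has taken the 7-OH proton (the phenoxide shields the butanoyl ketone), the ester enolate adds to the aryl lactone carbonyl, the only activated acyl group, and collapse of the adduct opens the ring to the phenoxide; the new ketone has no acidic C–H between its carbonyl groups and is flanked by a quaternary carbon, so neither quenching of the enolate nor a second addition should follow.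

Step 4
Reactants: 9 methyl 5-(3-butanoyl-2,4-dihydroxy-6-methoxyphenyl)-2,2-dimethyl-3-oxopentanoate; 10 diketene (4-methylideneoxetan-2-one)
Product: 12 methyl 4-[(3-butanoyl-2,4-dihydroxy-6-methoxyphenyl)methyl]-2,2-dimethyl-3,5,7-trioxooctanoate, via trilithium enolate 11 (not isolated)
Conditions: LiN(SiMe3)2 (4.2 equiv), THF–DMPU (10:1), −78 → −40 °C, 1 h; diketene (1.1 equiv), −78 °C, 30 min; AcOH (5 equiv), −78 °C; work-up at pH 5; crude product used at once
Reagents that add atoms: diketene, C=C1CC(=O)O1
Why: Claisen-type C-acetoacetylation of a ketone enolate: the enolate opens diketene at its acyl carbon and the acetonyl enolate set free relays its charge to the new, more acidic C6 position, for which the fourth equivalent of base is reserved; 9 has only one enolisable carbon next to its aliphatic ketone (C4, since C2 is quaternary), the two phenoxides turn the butanoyl group into a vinylogous carboxylate that is neither deprotonated nor attacked, and any aryl acetoacetate formed through a phenoxide oxygen would be cleaved again by methanolysis in step 5.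

Step 5
Reactants: 12 methyl 4-[(3-butanoyl-2,4-dihydroxy-6-methoxyphenyl)methyl]-2,2-dimethyl-3,5,7-trioxooctanoate
Product: 14 2-acetyl-6-[(3-butanoyl-2,4-dihydroxy-6-methoxyphenyl)methyl]-3,5-dihydroxy-4,4-dimethylcyclohexa-2,5-dien-1-one (target), via magnesium diketonate 13 (not isolated)
Conditions: Mg(OMe)2 (6 equiv), MeOH, 45 °C, 8 h; then cold 1 M HCl to pH 3, EtOAc; chromatography or crystallisation
Reagents that add atoms: none
Why: Mg(OMe)2 turns the 5,7-diketone into its chelated enolate, C6 adds to the C1 ester carbonyl, methoxide leaves, and the 2-acetyl-1,3,5-trione enolises to the drawn form and is held as its strongly stabilised magnesium salt, which makes the closure irreversible. The closest known reaction type is the biomimetic Claisen (Dieckmann-type) cyclisation of 3,5,7-trioxoalkanoates to acylphloroglucinols. Ring B closes by 6-exo-trig attack of the enolate carbon on the ester carbonyl, and C6 is the only carbon nucleophile that reaches C1 through a six-membered transition state, which places acetyl outside the ring and the aryl-CH2 branch on it. No stereocentre is formed: C4 of 12 becomes an sp2 enol carbon and the product is achiral. The step needs carbon over oxygen acylation and Claisen over aldol closure: the quaternary C2 removes the C2-to-C7 aldol path that leads unsubstituted triketo esters to resorcylates, keeps the ester outside the enolate system and so electrophilic, and favours the folded conformer (Thorpe–Ingold effect), while the mild base leaves the C8 methyl un-ionised. An enol lactone formed through oxygen would be reopened by methoxide and drained into the far more acidic carbocycle, and the moderate temperature should limit retro-Michael loss of the aryl-CH2 branch.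

Compound list

1 | 1-(2,4,6-trihydroxyphenyl)butan-1-one | CCCC(=O)c1c(O)cc(O)cc1O | starting material
2 | dimethyl sulfate | COS(=O)(=O)OC | starting material
3 | 1-(2,6-dihydroxy-4-methoxyphenyl)butan-1-one | CCCC(=O)c1c(O)cc(OC)cc1O | intermediate
4 | acrylic acid (prop-2-enoic acid) | C=CC(=O)O | starting material
5 | 3-(3-butanoyl-2,4-dihydroxy-6-methoxyphenyl)propanoic acid | CCCC(=O)c1c(O)cc(OC)c(CCC(=O)O)c1O | intermediate (not isolated)
6 | 8-butanoyl-7-hydroxy-5-methoxy-3,4-dihydro-2H-chromen-2-one | CCCC(=O)c1c(O)cc(OC)c2CCC(=O)Oc12 | intermediate
7 | methyl 2-methylpropanoate (methyl isobutyrate) | COC(=O)C(C)C | starting material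
8 | lithium 1-methoxy-2-methylprop-1-en-1-olate | [Li+].COC([O-])=C(C)C | intermediate (not isolated)
9 | methyl 5-(3-butanoyl-2,4-dihydroxy-6-methoxyphenyl)-2,2-dimethyl-3-oxopentanoate | CCCC(=O)c1c(O)cc(OC)c(CCC(=O)C(C)(C)C(=O)OC)c1O | intermediate
10 | diketene (4-methylideneoxetan-2-one) | C=C1CC(=O)O1 | starting material
11 | trilithium bis(phenoxide) C4-enolate of 9 | [Li+].[Li+].[Li+].CCCC(=O)c1c([O-])cc(OC)c(CC=C([O-])C(C)(C)C(=O)OC)c1[O-] | intermediate (not isolated)
12 | methyl 4-[(3-butanoyl-2,4-dihydroxy-6-methoxyphenyl)methyl]-2,2-dimethyl-3,5,7-trioxooctanoate (racemic at C4, configurationally labile) | CCCC(=O)c1c(O)cc(OC)c(CC(C(=O)CC(C)=O)C(=O)C(C)(C)C(=O)OC)c1O | intermediate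
13 | methoxymagnesium 5,7-diketonate of 12 | CCCC(=O)c1c(O)cc(OC)c(CC(C(=O)C=C(C)[O-])C(=O)C(C)(C)C(=O)OC)c1O.[Mg+2].C[O-] | intermediate (not isolated)
14 | 2-acetyl-6-[(3-butanoyl-2,4-dihydroxy-6-methoxyphenyl)methyl]-3,5-dihydroxy-4,4-dimethylcyclohexa-2,5-dien-1-one (achiral) | CCCC(=O)c1c(O)cc(OC)c(CC2=C(O)C(C)(C)C(O)=C(C(C)=O)C2=O)c1O | target

Total step count: 5. Longest linear sequence: 5 steps (1 → 3 → 6 → 9 → 12 → 14).

Steps most likely to fail

Step 5 (ring closure). The triketo ester could close through oxygen to an enol lactone that does not reopen, the terminal methyl could close by aldol addition on C3 and aromatise to a resorcinol, or methoxide could cut the chain by retro-Claisen cleavage or expel the aryl-CH2 branch by retro-Michael reaction. The fallback would close ring B before the acetyl group is present, so that only one closure is possible. Setting out from 9, its enolate 11 would be C-acetylated with N-methoxy-N-methylacetamide to methyl 4-acetyl-5-(3-butanoyl-2,4-dihydroxy-6-methoxyphenyl)-2,2-dimethyl-3-oxopentanoate F1. Excess KOC(CH3)3 in THF would then form the diketone dianion, whose terminal methyl carbon should close on the ester (Hauser-type dianion acylation, as in the dimedone synthesis) to 6-[(3-butanoyl-2,4-dihydroxy-6-methoxyphenyl)methyl]-3,5-dihydroxy-4,4-dimethylcyclohexa-2,5-dien-1-one F2. C-acetylation of its free ring carbon with acetic anhydride and BF3·OEt2, followed by mild methanolysis of O-acetates (K2CO3, MeOH), would come back to the route at 14.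

Step 4 (acetoacetylation). Diketene could acylate the phenoxide or enolate oxygens instead of carbon, could polymerise, or the enolate could be quenched by proton transfer from the more acidic product. The fallback would use a masked acetoacetate ester in a conventional Claisen acylation. Setting out from 9, the enolate 11 would be acylated with ethyl (2-methyl-1,3-dioxolan-2-yl)acetate to the ketal methyl 4-[(3-butanoyl-2,4-dihydroxy-6-methoxyphenyl)methyl]-2,2-dimethyl-6-(2-methyl-1,3-dioxolan-2-yl)-3,5-dioxohexanoate F3. Hydrolysis of the ketal (pyridinium 4-toluenesulfonate, acetone–water, 40 °C) would come back to the route at 12.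

Step 2 (lactone annulation). The acid could acylate the ring instead of alkylating it, which would lead to a chromanone; acrylic acid could polymerise; or the ring, deactivated by its protonated acyl group, could react too slowly. The fallback would build the lactone at the coumarin oxidation level. Setting out from 3, hydroarylation of ethyl propiolate (Pd(OAc)2 cat., CF3CO2H, CH2Cl2, rt) with spontaneous lactonisation should give 8-butanoyl-7-hydroxy-5-methoxy-2H-chromen-2-one F4. Hydrogenation of its C3–C4 double bond (H2, Pd/C, EtOAc, rt) would come back to the route at 6.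

Further compounds

F1 | step 5 | methyl 4-acetyl-5-(3-butanoyl-2,4-dihydroxy-6-methoxyphenyl)-2,2-dimethyl-3-oxopentanoate (racemic, labile) | CCCC(=O)c1c(O)cc(OC)c(CC(C(C)=O)C(=O)C(C)(C)C(=O)OC)c1O
F2 | step 5 | 6-[(3-butanoyl-2,4-dihydroxy-6-methoxyphenyl)methyl]-3,5-dihydroxy-4,4-dimethylcyclohexa-2,5-dien-1-one | CCCC(=O)c1c(O)cc(OC)c(CC2=C(O)C(C)(C)C(O)=CC2=O)c1O
F3 | step 4 | methyl 4-[(3-butanoyl-2,4-dihydroxy-6-methoxyphenyl)methyl]-2,2-dimethyl-6-(2-methyl-1,3-dioxolan-2-yl)-3,5-dioxohexanoate (racemic, labile) | CCCC(=O)c1c(O)cc(OC)c(CC(C(=O)CC2(C)OCCO2)C(=O)C(C)(C)C(=O)OC)c1O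
F4 | step 2 | 8-butanoyl-7-hydroxy-5-methoxy-2H-chromen-2-one | CCCC(=O)c1c(O)cc(OC)c2C=CC(=O)Oc12
A1 | direct plan | acetylfilicinic acid (2-acetyl-3,5-dihydroxy-4,4-dimethylcyclohexa-2,5-dien-1-one) | CC(=O)C1=C(O)C(C)(C)C(O)=CC1=O
A2 | direct plan | 1-{3-[(dimethylamino)methyl]-2,6-dihydroxy-4-methoxyphenyl}butan-1-one | CCCC(=O)c1c(O)cc(OC)c(CN(C)C)c1O
A3 | direct plan | 2-butanoyl-3-hydroxy-5-methoxy-6-methylidenecyclohexa-2,4-dien-1-one (o-quinone methide) | C=C1C(OC)=CC(O)=C(C(=O)CCC)C1=O
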